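Each unit of target consumes one unit of first nucleophile and one of substrate, so the first nucleophile's charge is the first limit to check.

    substrate → intermediate (k1 = 0.054 s⁻¹, Ea1 = 86.0 kJ mol⁻¹)
    second nucleophile + intermediate → other capture product (k2 = 0.38 L mol⁻¹ s⁻¹, Ea2 = 64.0 kJ mol⁻¹)
    solid second nucleophile ⇌ second nucleophile, rate k3*(cs3 - [second nucleophile]) while solid is left; crystals form when [second nucleophile] > cs3 (cs3 = 0.25 M, k3 = 0.027 s⁻¹)
    first nucleophile + intermediate → target (k4 = 0.47 L mol⁻¹ s⁻¹, Ea4 = 60.0 kJ mol⁻¹)
    (constants at 80 °C)

| setting | Tuesday's | Friday's | Sunday's | Wednesday's |
|---|---|---|---|---|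
| substrate | 1.7 M | 1.7 M | 1.7 M | 1.7 M |
| first nucleophile | 0.850 M | 0.850 M | 0.850 M | 0.850 M |
| solid second nucleophile | 1.70 M | 1.70 M | 1.70 M | 1.70 M |
| temperature | 95 °C | 80 °C | 110 °C | 65 °C |
| time | 10 min | 10 min | 10 min | 10 min |

- solid, in amounts per volume of the solution: solid second nucleophile
- all constants are for 80 °C and move with temperature by the activation energies
- at the start none of the solid second nucleophile is in solution

- the flask with the highest amount of target, in percent of the substrate charged ("all alike" if they lie within 1.5 percentage points) (Tuesday's / Friday's / Sunday's / Wednesday's / all alike)
- final target, as a percentage of the substrate charged, in Tuesday's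
- final target, as a percentage of the substrate charged, in Friday's
- final target, as a percentage of the substrate charged, in Sunday's
- final target, as a percentage of the substrate charged, in Wednesday's

1. **Cap.** The first nucleophile is the limiting reagent for target, and it caps target at 50.0 % of the substrate charged.

2. **Time.** Wednesday's is the coldest flask. The logarithm of k1 runs straight in reciprocal temperature, and on that scale 80 °C lies less than midway from 65 °C to 110 °C, so k1 falls from 80 °C to 65 °C by less than the square root of the span factor 36. Step 1 in Wednesday's therefore stands above 0.538 min⁻¹. So 10 min is more than 5.38 lifetimes, and less than 0.463 % of the substrate remains.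

3. **Rival.** Suppose [second nucleophile] stands at its solubility. Then the two captures run level when [first nucleophile] equals the crossover concentration q = k2·cs3/k4 = 0.202 M, a selectivity factor written as a concentration. Each q of other capture product formed then lowers [first nucleophile] by a factor of e.

4. **Temperature.** Across the series, q shifts by at most a factor of 1.18, so 0.239 M is a ceiling for the four flasks.

5. **Floor.** Once the substrate has turned over, the part beyond the cap ends as other capture product, at least 0.850 M. That leaves at most 0.0242 M of first nucleophile, so target reaches at least 48.6 %. The gap to the cap is 1.4 percentage points, less than the margin of 1.5 points.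

6. **Weak link.** Step 3 assumed the solubility from the start, but [second nucleophile] starts at zero. In Friday's, the substrate lifetime of 18.5 s is shorter than the dissolving time of 37.0 s. So q overstates the rival there, and the floor stands. My reckoning commits to a range: each flask between floor and cap, verdict all alike.

The forecast names all alike, with 50 %, 50 % and 50 % for the three hotter flasks and 49.7 % for Wednesday's, on the ground that “all four flasks sit essentially at the cap”. That lies inside my range.

The simulation gives all alike: 50.0 %, 50.0 %, 50.0 % and 50.0 % in Tuesday's, Friday's, Sunday's and Wednesday's. Wednesday's keeps 0.014 % of its first nucleophile at 10.0 min. Wednesday's neighbour, charged with 0.68 M of substrate, holds 1.25 equiv of first nucleophile, so the cap gives way to q. Ea2 exceeds Ea4, so q at 80 °C serves as a ceiling for this cold flask. Halfway through, [first nucleophile] stands near 0.510 M, so the reckoned target is 71.6 %. The neighbour's run lies above that: target 80.5 %, other capture product 19.5 %, and 36 % of the first nucleophile's charge left.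

(All constants are assumed; the result is computed.)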